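## Analysis of the target

The target is a daucane sesquiterpenoid ester built on a trans-fused hydroazulene. Daucane numbering is used for every atom label: ring A is C1–C5, ring B is C5–C10 plus C1, C11–C13 are the isopropyl group, C14 is the methyl on C8 and C15 the methyl on C1. The α face is the face of ring B that carries the C6 oxygen.

It has six stereocentres (1R,4R,5S,6S,8R,9S): the quaternary C1 (methyl β), the fully substituted carbinol C4 (OH β, isopropyl α), the fusion methine C5 (H α), the ester carbon C6 (O α), and the epoxide carbons C8 and C9 (oxygen α, C14 β). H5, the C6 oxygen and the epoxide oxygen therefore share the α face, while C15 and the C4 hydroxyl sit on the β face.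

The sensitive groups are the trisubstituted epoxide (acid, transannular attack by the hydroxyls), the tertiary alcohol (dehydration) and the aryl ester. The epoxide and the ester are left to the last two steps.

The difficulty is the contiguous array C4–C5–C6 beside the quaternary C1 on a mobile seven-membered ring, where relative configuration is hard to relay.

The strategy rests on one coincidence of structure. O6 together with C6–C7–C8(C14)–C9 is the oxygen and the four ring carbons of 3-methylfuran. Ring B can therefore be made as an 8-oxabicyclo[3.2.1]octadiene in which the oxygen bridge C6–O–C9 (both bonds α) is the future C6 oxygen and the three-carbon bridge is C5–C1–C10. This rigid bicycle then serves as the template for C1, C5 and C4 before the bridge is opened at C9.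

## Retrosynthetic reasoning

**Ester C–O bond.** 16 is cut at the acyl–O6 bond into epoxy diol 14 and acid 15. This comes last because the aroyl group would otherwise be exposed to organometallic and reducing reagents. The forward acylation only has to tell the secondary C6 hydroxyl from the tertiary C4 hydroxyl.

**Epoxide.** 14 goes back to alkene 13. The homoallylic 6α-hydroxyl and the β-oriented C15 both point an oxidant to the α face of C8=C9, so the epoxide is placed while that hydroxyl is still free.

**C9–O bond of the bridge.** In 13 the C6 hydroxyl and the C8=C9 alkene are what remains of an ether bridge from O6 to C9; reconnecting it leads to chloride 12 and then to alkene 11. The forward opening must break C9–O and not C6–O, and must leave the alkene at C8=C9. That requires electron density at C8, the methyl-bearing carbon. Hydrometalation-type reductive openings would put the metal on the less substituted C7 and expel the oxygen from C6, so they are not used. A Markovnikov hydrogen-atom-transfer hydrochlorination puts chlorine on C8, and two-electron reduction of that chloride gives a C8 carbanion whose only β-leaving group is the bridge oxygen on C9.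

**C4–isopropyl bond.** 11 is cut to ketone 10. On the rigid tricycle the β face of the C4 carbonyl is screened by the axial C15 and by C7, so a nucleophile should enter from the α face and leave the hydroxyl β.

**C3–C4 bond (ring A).** 10 is opened to aldehyde 9, a 4-pentenal whose aldehyde carbon is C4 and whose vinyl group is C2=C3. The forward reaction is an intramolecular alkene hydroacylation. It forms the cyclopentanone from two groups that are already trans-diequatorial on the pyran chair of the bicycle, so no new stereocentre is at stake.

**C1–C2 bond and C5–H.** 9 is cut to enal 7. A vinylcopper reagent must add to C1 from the exo face (the face of the oxygen bridge), which makes C2 α and C15 β. The resulting enol derivative must be protonated at C5 from the same exo face, which makes H5 α. The aldehyde oxidation level is chosen because a fully substituted β-carbon is a poor acceptor in an ester but an acceptable one in a silyl-activated enal, and because the aldehyde is what the hydroacylation needs.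

**Oxidation level.** 7 comes from ester 5 through allylic alcohol 6 by reduction and re-oxidation.

**C5–C6 and C9–C10 (key disconnection).** 5 is cut into vinyldiazoester 2 and 3-methylfuran 3. A rhodium vinylcarbenoid cyclopropanates the furan double bond remote from the methyl group, and the cis-divinylcyclopropane 4 rearranges. This closes ring B, sets C6 and C9 in one absolute sense under catalyst control, and delivers O6 and C14 already in place. The forward reaction must choose one enantioface and the less substituted furan double bond.

**Diazo group.** 2 comes from the conjugated ester 1 by deconjugative diazo transfer.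

## Alternatives that were turned down

**Alternative 1:**
- Disconnection: C1–C5 and C6–C7 are cut together. Both rings unravel to the open-chain enyne A2, a 1-alkenyl-1-siloxycyclopropane (alkene C1=C10, cyclopropane C7–C8–C9) tethered through C2–C3–C4 to the terminal alkyne C5≡C6. The C4 carbinol is derived from valine.
- Forward key step: [Rh(CO)2Cl]2 (monovalent rhodium) would effect an intramolecular (5+2) cycloaddition to the bicyclic diene A1.
- For it: two rings, the quaternary carbon and nearly the whole skeleton arise in one catalytic step, and C4 is secure from the chiral pool. In rings formed per step it is stronger than the chosen route.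
- Against it: C1 has to be set from C4 across a flexible three-atom tether while a trisubstituted alkene terminus is forced into a quaternary centre, the least favourable pattern for this cycloaddition. A1 lacks C14 and the C6 oxygen and carries its oxygen on C9. C8 would have to be methylated although the enol ether points towards C10, the C9 oxygen removed with the alkene placed at C8=C9, and C5=C6 hydrated face- and chemoselectively beside that second alkene. The fully substituted carbinol of A2 also costs several steps.
- Comparison: the furan route places O6 and C14 correctly from the start and relays configuration through a rigid bicycle, at the price of a separate annulation of ring A.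

**Alternative 2:**
- Disconnection: C4–C5, as a retro-aldol, back to cycloheptenone A4, which carries the quaternary C1 (set by conjugate addition) and a 4-methyl-3-oxopentyl chain.
- Forward key step: the C5 enolate of the C6 enone, made with a lithium amide or an equilibrating base, adds to the isopropyl ketone and gives β-hydroxy enone A3.
- For it: only classical reagents, no diazo compound and no precious metal; the C7=C8 enone offers handles at C6 and C8. In cost and in robustness of the single operations it is stronger.
- Against it: addition of a ketone enolate to a hindered isopropyl ketone is reversible and thermodynamically weak (retro-aldol, or dehydration to the C4=C5 enone). The enone can enolise towards C5 or through C9, and the side-chain ketone can enolise as well. C4, C5 and the trans ring fusion would all have to emerge from one equilibrating step in which the cis-fused aldol is the likely sink. Afterwards the C6 ketone must be reduced by hydride attack on the hindered β face, and the alkene moved out of conjugation from C7=C8 to C8=C9. The quaternary centre of A4 needs its own asymmetric step.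
- Comparison: the chosen route fixes C6 in the cycloaddition and sets C5 and C4 by kinetically controlled exo-face reactions on a rigid frame, instead of relying on an aldol equilibrium.

**Alternative 3:**
- Disconnection: C7–C8 and C9–C10. Ring B is assembled from vinylcyclopropane A6 (a bicyclo[3.1.0]hexane holding ring A, the quaternary C1, a C4 ketal and a 1-siloxyvinyl group on C5) and propyne A7.
- Forward key step: [Rh(CO)2Cl]2 (monovalent rhodium) cleaves the C5–C10 cyclopropane bond, inserts A7 and gives diene A5.
- For it: C14 and the C8=C9 alkene arrive exactly where the target has them, so neither a bridge opening nor a furan regiochemistry question arises. On this point it is stronger than the chosen route. C1 is set beforehand by an asymmetric cyclopropanation.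
- Against it: the orientation of the small alkyne A7 (methyl on C8 or on C9) is only weakly biased. The metal must cleave C5–C10 and not the ring-fusion bond C1–C5, and must then reductively eliminate at a neopentyl carbon next to C1. A5 is flat around C5=C6, so C5, C6 and later C4 are all set after the key step with little to guide them. A6 itself needs several steps.
- Comparison: the chosen strategy fixes the absolute configuration at C6 first and derives C5, C1 and C4 from it; what it gives up is the direct placement of the C8=C9 alkene.

Key step: step 2

Assumption: the route is written for the enantiomer of Rh2(PTAD)4 that gives (1S,5S)-5.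

## Route

Step 1
Reactants: 1 methyl 3-methylbut-2-enoate
Product: 2 methyl 2-diazo-3-methylbut-3-enoate
Conditions: p-ABSA, DBU, MeCN, 0 °C → rt; short silica plug, used at once
Reagents that add atoms: 4-acetamidobenzenesulfonyl azide (p-ABSA), CC(=O)Nc1ccc(cc1)S(=O)(=O)N=[N+]=[N-]
Why: Deconjugative Regitz diazo transfer: DBU removes a γ-proton, the extended dienolate attacks the sulfonyl azide through its α-carbon and the triazene collapses to the vinyldiazoester and the sulfonamide. The product cyclises slowly to a pyrazole and is therefore not stored.

Step 2
Reactants: 2 methyl 2-diazo-3-methylbut-3-enoate; 3 3-methylfuran (3–5 equiv)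
Product: 5 methyl (1S,5S)-3,6-dimethyl-8-oxabicyclo[3.2.1]octa-2,6-diene-2-carboxylate, via cis-divinylcyclopropane 4 (not isolated)
Conditions: Rh2(PTAD)4 (dirhodium tetrakis[(1-adamantyl)(N-phthalimido)acetate], divalent rhodium, 1 mol %, as the single enantiomer that gives 5), 2,2-dimethylbutane, slow addition of 2, −40 °C → rt
Reagents that add atoms: none
Why: The catalyst converts 2 into a donor/acceptor rhodium vinylcarbenoid, which cyclopropanates the unsubstituted C4=C5 bond of 3 (furan numbering), bonding first to the free α-carbon, to give 4 with the isopropenyl group endo. 4 then undergoes a boat-type Cope rearrangement at or below room temperature: the cyclopropane bond between the two alkenyl-bearing carbons breaks and the isopropenyl CH2 joins the furan C2, so that C5–C6 and C9–C10 (daucane numbering) are the two new skeletal bonds. The closest known reaction type is the tandem cyclopropanation/Cope rearrangement, a formal (4+3) cycloaddition, of rhodium vinylcarbenoids with furans. Ring B closes as the carbocyclic seven-membered ring of the oxabicycle by a suprafacial [3,3]-sigmatropic shift that joins a three-carbon carbenoid unit to the four-carbon furan diene. The cis relation of C6 and C9 is fixed by the oxygen bridge; their absolute sense is decided in the cyclopropanation by the furan enantioface that the chiral carboxylate ligands leave open. The step needs site selectivity for C4=C5 over C2=C3, which rests on the steric demand of the carbenoid against the methyl-bearing double bond, and the endo placement of the alkenyl group, which is inherent to donor/acceptor carbenoids. Excess furan and slow addition suppress carbenoid dimerisation, and the hydrocarbon solvent disfavours zwitterionic ring-opening of the furan.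

Step 3
Reactants: 5 methyl (1S,5S)-3,6-dimethyl-8-oxabicyclo[3.2.1]octa-2,6-diene-2-carboxylate
Product: 6 [(1S,5S)-3,6-dimethyl-8-oxabicyclo[3.2.1]octa-2,6-dien-2-yl]methanol
Conditions: DIBAL-H (2.5 equiv), CH2Cl2, −78 °C; Rochelle salt work-up
Reagents that add atoms: none
Why: Standard 1,2-reduction of a conjugated ester to the allylic alcohol with an aluminium hydride. At −78 °C the strained alkene and the ether bridge are not touched.

Step 4
Reactants: 6 [(1S,5S)-3,6-dimethyl-8-oxabicyclo[3.2.1]octa-2,6-dien-2-yl]methanol
Product: 7 (1S,5S)-3,6-dimethyl-8-oxabicyclo[3.2.1]octa-2,6-diene-2-carbaldehyde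
Conditions: activated MnO2, CH2Cl2, rt
Reagents that add atoms: none
Why: Selective heterogeneous oxidation of a primary allylic alcohol to the enal under neutral conditions that leave the acid-sensitive doubly allylic ether alone.

Step 5
Reactants: 7 (1S,5S)-3,6-dimethyl-8-oxabicyclo[3.2.1]octa-2,6-diene-2-carbaldehyde
Product: 9 (1S,2S,3S,5S)-3-ethenyl-3,6-dimethyl-8-oxabicyclo[3.2.1]oct-6-ene-2-carbaldehyde, via silyl enol ether 8 (not isolated)
Conditions: CH2=CHMgBr (2.2 equiv), CuBr·SMe2 (1.1 equiv), TMSCl, THF, −78 → −40 °C; then AcOH, H2O, THF, 0 °C
Reagents that add atoms: vinylmagnesium bromide, C=C[Mg]Br (chlorotrimethylsilane leaves its silyl group only in 8)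
Why: Chlorosilane-accelerated conjugate addition of a divinylcuprate to a β,β-disubstituted enal. The vinyl group enters C1 from the exo face, the face of the oxygen bridge, as nucleophiles do on the three-carbon bridge of 8-oxabicyclo[3.2.1]octenes, which makes C2 α and C15 β; immediate silylation to 8 prevents β-elimination of the bridge oxygen from the enolate. Mild acid then protonates C5 of 8 from the same exo face, because the endo face is flanked by the axial C15 and by C7, giving H5 α and the formyl group equatorial and trans to the vinyl group.

Step 6
Reactants: 9 (1S,2S,3S,5S)-3-ethenyl-3,6-dimethyl-8-oxabicyclo[3.2.1]oct-6-ene-2-carbaldehyde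
Product: 10 6α,9α-epoxy-11,12,13-trinordauc-7-en-4-one (ring A cyclopentanone, H5 α, C15 β, trans ring fusion)
Conditions: [Rh(nbd)(dppe)]BF4 (5 mol %, monovalent rhodium; norbornadiene removed with H2, then Ar), CH2Cl2, rt
Reagents that add atoms: none
Why: Rhodium-catalysed intramolecular hydroacylation of a 4-pentenal: the metal inserts into the aldehyde C–H bond, the hydride adds to C2 of the vinyl group and reductive elimination forms C3–C4. The quaternary carbon between aldehyde and alkene favours cyclisation, and the trisubstituted C7=C8 alkene, although also in a 4-pentenal relation, is too substituted to compete. The neutral conditions leave the epimerisable C5 and the β-alkoxy carbonyl unit untouched.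

Step 7
Reactants: 10 6α,9α-epoxy-11,12,13-trinordauc-7-en-4-one
Product: 11 6α,9α-epoxydauc-7-en-4β-ol (isopropyl α at C4)
Conditions: i-PrMgCl, CeCl3 (dried), THF, −78 °C; aq. NH4Cl
Reagents that add atoms: isopropylmagnesium chloride, CC(C)[Mg]Cl
Why: Organocerium 1,2-addition, chosen because the weakly basic reagent adds to hindered, enolisable ketones without enolisation, reduction or β-elimination of the bridge oxygen. The β face of the C4 carbonyl is shielded by the axial C15 and by C7, so the isopropyl group should enter from the α face and set C4 with the hydroxyl β.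

Step 8
Reactants: 11 6α,9α-epoxydauc-7-en-4β-ol
Product: 12 8α-chloro-6α,9α-epoxydaucan-4β-ol (C14 β)
Conditions: Co(acac)2 (divalent cobalt), t-BuOOH, Et3SiH, TsCl, n-PrOH, rt
Reagents that add atoms: 4-toluenesulfonyl chloride, Cc1ccc(cc1)S(Cl)(=O)=O
Why: Mukaiyama-type hydrogen-atom-transfer hydrochlorination: a cobalt hydride gives a hydrogen atom to the less substituted C7, and the tertiary C8 radical takes chlorine from the sulfonyl chloride on the open exo face. The radical pathway gives Markovnikov regiochemistry without a C8 cation, so Wagner–Meerwein shifts of the bicycle are avoided; the C8 configuration is of no consequence.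

Step 9
Reactants: 12 8α-chloro-6α,9α-epoxydaucan-4β-ol
Product: 13 dauc-8-ene-4β,6α-diol (jaeschkeanadiol)
Conditions: LiDBB (lithium 4,4′-di-tert-butylbiphenylide, 4 equiv), THF, −78 °C; aq. NH4Cl
Reagents that add atoms: none
Why: Boord-type reductive fragmentation of a β-chloro ether: after the hydroxyl is converted to its alkoxide, two electron transfers turn the tertiary chloride into a C8 carbanion, which expels the only β-leaving group, the bridge oxygen on C9. This places the alkene at C8=C9, leaves C7 as CH2 and frees the oxygen on C6 with its α configuration unchanged.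

Step 10
Reactants: 13 dauc-8-ene-4β,6α-diol
Product: 14 8α,9α-epoxydaucane-4β,6α-diol
Conditions: VO(acac)2 (3 mol %), t-BuOOH, CH2Cl2, 0 °C → rt
Reagents that add atoms: tert-butyl hydroperoxide, CC(C)(C)OO
Why: Vanadium-catalysed hydroxyl-directed epoxidation: the homoallylic 6α-hydroxyl binds the vanadium peroxide and delivers oxygen to the α face of C8=C9, the face that is also remote from C15. This sets C8 and C9 under neutral conditions that spare the new epoxide.

Step 11
Reactants: 14 8α,9α-epoxydaucane-4β,6α-diol; 15 3,4-dimethoxybenzoic acid
Product: 16 8α,9α-epoxy-4β-hydroxydaucan-6α-yl 3,4-dimethoxybenzoate (CNP0251065.1)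
Conditions: EDC·HCl, DMAP, CH2Cl2, rt
Reagents that add atoms: none
Why: Steglich esterification: the acylpyridinium formed from 15 acylates the secondary C6 hydroxyl, while the tertiary C4 hydroxyl is too hindered to react. The basic, non-acidic medium keeps the epoxide intact.

## Compound list

1 | methyl 3-methylbut-2-enoate | CC(C)=CC(=O)OC | starting material
2 | methyl 2-diazo-3-methylbut-3-enoate | C=C(C)C(=[N+]=[N-])C(=O)OC | intermediate
3 | 3-methylfuran | Cc1ccoc1 | starting material
4 | methyl (1S,5S,6R)-4-methyl-6-(prop-1-en-2-yl)-2-oxabicyclo[3.1.0]hex-3-ene-6-carboxylate (isopropenyl endo) | COC(=O)[C@]1(C(C)=C)[C@H]2OC=C(C)[C@@H]12 | intermediate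
5 | methyl (1S,5S)-3,6-dimethyl-8-oxabicyclo[3.2.1]octa-2,6-diene-2-carboxylate | COC(=O)C1=C(C)C[C@@H]2O[C@H]1C=C2C | intermediate
6 | [(1S,5S)-3,6-dimethyl-8-oxabicyclo[3.2.1]octa-2,6-dien-2-yl]methanol | OCC1=C(C)C[C@@H]2O[C@H]1C=C2C | intermediate
7 | (1S,5S)-3,6-dimethyl-8-oxabicyclo[3.2.1]octa-2,6-diene-2-carbaldehyde | O=CC1=C(C)C[C@@H]2O[C@H]1C=C2C | intermediate
8 | {[(1S,3S,5S)-3-ethenyl-3,6-dimethyl-8-oxabicyclo[3.2.1]oct-6-en-2-ylidene]methoxy}trimethylsilane (enol ether geometry not defined) | C[Si](C)(C)OC=C1[C@@H]2C=C(C)[C@@H](O2)C[C@@]1(C)C=C | intermediate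
9 | (1S,2S,3S,5S)-3-ethenyl-3,6-dimethyl-8-oxabicyclo[3.2.1]oct-6-ene-2-carbaldehyde | O=C[C@@H]1[C@@H]2C=C(C)[C@@H](O2)C[C@@]1(C)C=C | intermediate
10 | 6α,9α-epoxy-11,12,13-trinordauc-7-en-4-one (H5 α, C15 β) | O=C1CC[C@]2(C)C[C@@H]3O[C@@H](C=C3C)[C@@H]12 | intermediate
11 | 6α,9α-epoxydauc-7-en-4β-ol | CC(C)[C@]1(O)CC[C@]2(C)C[C@@H]3O[C@@H](C=C3C)[C@@H]12 | intermediate
12 | 8α-chloro-6α,9α-epoxydaucan-4β-ol | CC(C)[C@]1(O)CC[C@]2(C)C[C@@H]3O[C@@H](C[C@@]3(C)Cl)[C@@H]12 | intermediate
13 | dauc-8-ene-4β,6α-diol (jaeschkeanadiol) | CC(C)[C@]1(O)CC[C@]2(C)CC=C(C)C[C@H](O)[C@@H]12 | intermediate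
14 | 8α,9α-epoxydaucane-4β,6α-diol | CC(C)[C@]1(O)CC[C@]2(C)C[C@@H]3O[C@]3(C)C[C@H](O)[C@@H]12 | intermediate
15 | 3,4-dimethoxybenzoic acid | COc1ccc(C(=O)O)cc1OC | starting material
16 | 8α,9α-epoxy-4β-hydroxydaucan-6α-yl 3,4-dimethoxybenzoate (CNP0251065.1) | COc1ccc(C(=O)O[C@H]2C[C@@]3(C)O[C@H]3C[C@@]3(C)CC[C@@](O)(C(C)C)[C@H]23)cc1OC | target

## Step count and least certain steps

Total step count: 11. Longest linear sequence: 11 steps (1 to 16); 3 and 15 enter in steps 2 and 11.

**Step 2 (key step).** The most likely failure is loss of site control. Attack of the carbenoid on the furan α-carbon next to the methyl group is electronically favoured, because the methyl group stabilises the charge that develops, and it would lead through the same cascade to the isomer with the methyl group on C7. Erosion of enantioselectivity and ring-opening of the furan to trienes are lesser concerns. Fallback: the methyl-bearing double bond is blocked and deactivated with a removable carboxyl group. 2-(Trimethylsilyl)ethyl 3-methylfuran-2-carboxylate F1, made from commercial 3-methylfuran-2-carboxylic acid and 2-(trimethylsilyl)ethanol, is used in place of 3 with 2 under Rh2(PTAD)4 of the handedness required for F2. Furan-2-carboxylates are cyclopropanated only at the remote, electron-richer C4=C5 bond, and the Cope step should then give the bridgehead diester 2-methyl 5-[2-(trimethylsilyl)ethyl] (1S,5S)-3,6-dimethyl-8-oxabicyclo[3.2.1]octa-2,6-diene-2,5-dicarboxylate F2. Fluoride (TBAF) frees the bridgehead C9 carboxylic acid F3. This is converted with N-hydroxypyridine-2-thione and DCC into the thiohydroxamate ester F4, and Barton decarboxylation (t-BuSH, visible light) replaces the carboxyl group by hydrogen. The route is rejoined at 5.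

**Step 5.** The β-carbon is fully substituted, so 1,2-addition to the aldehyde or failure to add at all is the main risk. If silylation lags, the enolate may also expel the bridge oxygen from C6.

**Step 6.** The likely failure is catalyst deactivation by decarbonylation of the hindered aldehyde. Prolonged reaction times would also expose 9 to epimerisation at C5 or loss of the β-alkoxy bridge. Fallback: an anionic closure of ring A that forms the carbinol directly, setting out from 9. Isopropylmagnesium chloride with CeCl3 gives the secondary alcohol 1-[(1S,2R,3S,5S)-3-ethenyl-3,6-dimethyl-8-oxabicyclo[3.2.1]oct-6-en-2-yl]-2-methylpropan-1-ol F5 as an epimer mixture. Dess–Martin oxidation gives the isopropyl ketone F6, 1-[(1S,2S,3S,5S)-3-ethenyl-3,6-dimethyl-8-oxabicyclo[3.2.1]oct-6-en-2-yl]-2-methylpropan-1-one. 9-BBN hydroborates only the terminal vinyl group, and oxidation with NaBO3 gives the hydroxy ketone 1-[(1S,2S,3R,5S)-3-(2-hydroxyethyl)-3,6-dimethyl-8-oxabicyclo[3.2.1]oct-6-en-2-yl]-2-methylpropan-1-one F7. An Appel reaction (I2, PPh3, imidazole) gives the iodide 1-[(1S,2S,3S,5S)-3-(2-iodoethyl)-3,6-dimethyl-8-oxabicyclo[3.2.1]oct-6-en-2-yl]-2-methylpropan-1-one F8. A Barbier cyclisation with SmI2 (divalent samarium) and HMPA closes C3–C4; the isopropyl group should stay away from the axial C15, which leaves the hydroxyl β. The route is rejoined at 11, so step 7 is replaced as well.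

**Step 8.** The tertiary C8 radical may take a hydrogen atom faster than chlorine, which reduces the alkene, or hydrogen-atom transfer to the hindered bicyclic alkene may be slow. Fallback: the bridge is opened by conjugate reduction and β-elimination through C14, setting out from 11. Allylic oxidation of C14 (SeO2, t-BuOOH, then MnO2) gives 4β-hydroxy-6α,9α-epoxydauc-7-en-14-al F9. One equivalent of hydride from [(Ph3P)CuH]6 adds to C7, and the resulting enolate, whose α-carbon is C8, expels the bridge oxygen from C9 to give 4β,6α-dihydroxydauc-8-en-14-al F10. Luche reduction (NaBH4, CeCl3) gives dauc-8-ene-4β,6α,14-triol F11. The primary allylic hydroxyl is converted selectively (MsCl, LiCl, 2,4,6-collidine) into 14-chlorodauc-8-ene-4β,6α-diol F12, and direct displacement with LiBHEt3 restores the methyl group. The route is rejoined at 13, so steps 8 and 9 are replaced.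

## Further compounds

F1 | step 2 | 2-(trimethylsilyl)ethyl 3-methylfuran-2-carboxylate | Cc1ccoc1C(=O)OCC[Si](C)(C)C
F2 | step 2 | 2-methyl 5-[2-(trimethylsilyl)ethyl] (1S,5S)-3,6-dimethyl-8-oxabicyclo[3.2.1]octa-2,6-diene-2,5-dicarboxylate | COC(=O)C1=C(C)C[C@]2(C(=O)OCC[Si](C)(C)C)O[C@H]1C=C2C
F3 | step 2 | bridgehead C9 carboxylic acid of 5 | COC(=O)C1=C(C)C[C@]2(C(=O)O)O[C@H]1C=C2C
F4 | step 2 | 2-thioxopyridin-1(2H)-yl ester of F3 | COC(=O)C1=C(C)C[C@]2(C(=O)On3ccccc3=S)O[C@H]1C=C2C
F5 | step 6 | 1-[(1S,2R,3S,5S)-3-ethenyl-3,6-dimethyl-8-oxabicyclo[3.2.1]oct-6-en-2-yl]-2-methylpropan-1-ol | CC(C)C(O)[C@@H]1[C@@H]2C=C(C)[C@@H](O2)C[C@@]1(C)C=C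
F6 | step 6 | 1-[(1S,2S,3S,5S)-3-ethenyl-3,6-dimethyl-8-oxabicyclo[3.2.1]oct-6-en-2-yl]-2-methylpropan-1-one | CC(C)C(=O)[C@@H]1[C@@H]2C=C(C)[C@@H](O2)C[C@@]1(C)C=C
F7 | step 6 | 1-[(1S,2S,3R,5S)-3-(2-hydroxyethyl)-3,6-dimethyl-8-oxabicyclo[3.2.1]oct-6-en-2-yl]-2-methylpropan-1-one | CC(C)C(=O)[C@@H]1[C@@H]2C=C(C)[C@@H](O2)C[C@@]1(C)CCO
F8 | step 6 | 1-[(1S,2S,3S,5S)-3-(2-iodoethyl)-3,6-dimethyl-8-oxabicyclo[3.2.1]oct-6-en-2-yl]-2-methylpropan-1-one | CC(C)C(=O)[C@@H]1[C@@H]2C=C(C)[C@@H](O2)C[C@@]1(C)CCI
F9 | step 8 | 4β-hydroxy-6α,9α-epoxydauc-7-en-14-al | CC(C)[C@]1(O)CC[C@]2(C)C[C@@H]3O[C@@H](C=C3C=O)[C@@H]12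
F10 | step 8 | 4β,6α-dihydroxydauc-8-en-14-al | CC(C)[C@]1(O)CC[C@]2(C)CC=C(C=O)C[C@H](O)[C@@H]12
F11 | step 8 | dauc-8-ene-4β,6α,14-triol | CC(C)[C@]1(O)CC[C@]2(C)CC=C(CO)C[C@H](O)[C@@H]12
F12 | step 8 | 14-chlorodauc-8-ene-4β,6α-diol | CC(C)[C@]1(O)CC[C@]2(C)CC=C(CCl)C[C@H](O)[C@@H]12
A1 | alternative 1 | 9-(tert-butyldimethylsilyloxy)-4β-(triethylsilyloxy)-14-nordauca-5,9-diene | CC(C)(C)[Si](C)(C)OC1=C[C@@]2(C)CC[C@@](O[Si](CC)(CC)CC)(C(C)C)C2=CCC1
A2 | alternative 1 | (1E,5R)-1-[1-(tert-butyldimethylsilyloxy)cyclopropyl]-5-ethynyl-2,6-dimethyl-5-(triethylsilyloxy)hept-1-ene | C#C[C@](O[Si](CC)(CC)CC)(C(C)C)CC/C(C)=C/C1(CC1)O[Si](C)(C)C(C)(C)C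
A3 | alternative 2 | 4β-hydroxydauc-7-en-6-one (H5 α) | O=C1C=C(C)CC[C@@]2(C)CC[C@@](O)(C(C)C)[C@H]12
A4 | alternative 2 | 3,6-dimethyl-6-(4-methyl-3-oxopentyl)cyclohept-2-en-1-one (quaternary carbon as C1 of the target) | CC(C)C(=O)CC[C@]1(C)CCC(C)=CC(=O)C1
A5 | alternative 3 | 6-(tert-butyldimethylsilyloxy)-11,12,13-trinordauca-5,8-dien-4-one ethylene ketal | CC(C)(C)[Si](C)(C)OC1=C2C3(OCCO3)CC[C@]2(C)CC=C(C)C1
A6 | alternative 3 | 1-[1-(tert-butyldimethylsilyloxy)ethenyl]-5-methylbicyclo[3.1.0]hexan-2-one ethylene ketal | C=C(O[Si](C)(C)C(C)(C)C)[C@]12C[C@@]1(C)CCC23OCCO3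
A7 | alternative 3 | propyne | CC#C
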